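**Assumption:** recombinant toluene dioxygenase whole cells (E. coli JM109(pDTG601)) are treated as an available biocatalyst, so toluene is the ring starting material. Labels C1–C14 are the target's bisabolane positions: ring C1–C6 with oxygens on C1 and C2, methyl on C3 and the side chain on C6; chain C7(=C14H2)–C8–C9–C10–C11.

## Retrosynthetic overview

1. Target ⇐ last-step Shi epoxidation (sets C10) of the tris-angelate diene ⇐ angeloylations and CBS reduction (sets C8) of a hydroxy enone.
2. Hydroxy enone ⇐ hydrolysis of a cis-fused bicyclic methyl ketal in which the C1 oxygen and C8 are tied together.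
3. Key step, C6–C7 bond: 5-exo vinyl-radical cyclization of a C1–O-tethered 2-bromoallyl ketal onto the diene of toluene cis-dihydrodiol (instead of joining a carvone-type ring to the chain by vinylmetal/aldehyde addition). The tether is made in one step from the unprotected diol, NBS and a prenylated methoxyallene that brings all eight side-chain carbons.
4. Ring stereocentres: C1/C2 from enzymatic cis-dihydroxylation of toluene, C6 from the tether, C3/C4 from C2–OH-directed epoxidation.
5. Ring order: carbocycle inherited from toluene; temporary tetrahydrofuran ketal ring (formed step 4, opened step 8); ring oxirane (step 5); side-chain oxirane last (step 11).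

## Route

Step 1
Reactants: 1 toluene
Product: 2 (1S,2R)-3-methylcyclohexa-3,5-diene-1,2-diol
Conditions: E. coli JM109(pDTG601) whole cells (toluene dioxygenase), air, glucose, phosphate buffer pH 7.2, 35 °C; EtOAc extraction, stored cold over a trace of Et3N
Reagents that add atoms: dioxygen, O=O
Why: enzymatic arene cis-dihydroxylation with toluene dioxygenase puts both oxygens of O2 on one face of the 2,3-bond and is known to give this diol in >99% ee, which fixes C1 (S) and C2 (R) of the ring.

Step 2
Reactants: 3 methoxyallene; 4 prenyl bromide (1-bromo-3-methylbut-2-ene)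
Product: 6 3-methoxy-6-methylhepta-1,2,5-triene, via 1-lithio-1-methoxyallene 5 (not isolated)
Conditions: n-BuLi, THF, −40 °C; then 4, −78 to −20 °C; distilled, stored over K2CO3
Reagents that add atoms: none
Why: α-lithiation of an alkoxyallene followed by SN2 alkylation with a primary allylic bromide is standard alkoxyallene chemistry, and no stereocentre is formed.

Step 3
Reactants: 2 (1S,2R)-3-methylcyclohexa-3,5-diene-1,2-diol; 6 3-methoxy-6-methylhepta-1,2,5-triene
Product: 7 (1R,6S)-6-[(2-bromo-3-methoxy-6-methylhepta-1,5-dien-3-yl)oxy]-2-methylcyclohexa-2,4-dien-1-ol (C1–O bromoketal; both ketal epimers)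
Conditions: 6 (1.2 equiv), NBS (1.05 equiv), solid K2CO3, CH2Cl2, −78 to −40 °C; Et3N-washed silica, used quickly
Reagents that add atoms: N-bromosuccinimide, O=C1CCC(=O)N1Br
Why: Proposed new method: NBS brominates the central allene carbon of 6 to give a tertiary bromo-oxocarbenium ion that should be captured by the less hindered C1–OH of the unprotected diol (C2–OH is flanked by the C3 methyl), the same steric bias that lets bulky silyl chlorides silylate the distal hydroxyl of 3-substituted cis-dihydrocatechols; the closest known reaction type is the NBS cohalogenation of methoxyallene with allylic alcohols to 2-bromoallyl mixed acetals (haloacetalization as for Ueno–Stork precursors), and the new ketal carbon is a stereorandom centre that is erased in step 8.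

Step 4
Reactants: 7 C1–O bromoketal
Product: 8 (3aR,7R,7aS)-2-methoxy-6-methyl-3-methylidene-2-(3-methylbut-2-en-1-yl)-2,3,3a,4,7,7a-hexahydro-1-benzofuran-7-ol (cis-fused bicyclic ketal; both ketal epimers)
Conditions: Bu3SnH (1.3 equiv, slow addition), AIBN (0.1 equiv), benzene (0.02 M), 80 °C; aq. KF work-up
Reagents that add atoms: none
Why: Ueno–Stork-type 5-exo-trig vinyl-radical cyclization in a tin hydride chain, in which the C7 radical held on the C1 oxygen can reach the diene terminus C6 only from the face of that oxygen, so the new C6–C7 bond is cis to C1–O (C6 = R), and the resulting allyl radical should take hydrogen mainly at the less hindered C5 terminus to leave the trisubstituted C3=C4 alkene.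

Step 5
Reactants: 8 cis-fused bicyclic ketal
Product: 9 epoxy alcohol (the cis-fused bicyclic ketal with its C3=C4 alkene converted to an oxirane on the face of the C2 hydroxyl; epoxide O, C2–OH, C1–O and C6–C7 all cis; both ketal epimers)
Conditions: VO(acac)2 (5 mol %), t-BuOOH (1.5 equiv, decane), CH2Cl2, 0 °C to rt
Reagents that add atoms: tert-butyl hydroperoxide, CC(C)(C)OO
Why: hydroxyl-directed epoxidation of a cyclic allylic alcohol with VO(acac)2/t-BuOOH delivers oxygen to C3=C4 from the face of the C2 hydroxyl (syn selectivity normally >20:1), setting C3 and C4 cis to the three existing substituents, while the undirected methylidene and prenyl alkenes are left alone.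

Step 6
Reactants: 10 angelic acid ((2Z)-2-methylbut-2-enoic acid)
Product: 11 angelic 2,4,6-trichlorobenzoic anhydride
Conditions: 2,4,6-trichlorobenzoyl chloride (1.0 equiv), Et3N (1.0 equiv), toluene, rt, 2 h; Et3N·HCl filtered off under argon; one batch, kept as a titrated toluene stock solution at −20 °C for both esterifications
Reagents that add atoms: 2,4,6-trichlorobenzoyl chloride, O=C(Cl)c1c(Cl)cc(Cl)cc1Cl
Why: acyl substitution of the triethylammonium angelate on the acid chloride gives the Yamaguchi mixed anhydride, and without a nucleophilic catalyst at room temperature the Z double bond does not isomerize; no stereocentre is involved.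

Step 7
Reactants: 9 epoxy alcohol; 11 angelic 2,4,6-trichlorobenzoic anhydride
Product: 12 C2-O-angeloyl epoxy ketal (the epoxy alcohol with its C2 hydroxyl as the (2Z)-2-methylbut-2-enoate; both ketal epimers)
Conditions: 11 (3 equiv), Et3N (3 equiv), toluene, 75 °C (no DMAP)
Reagents that add atoms: none
Why: Yamaguchi-type esterification with the preformed mixed anhydride, in which the two ortho chlorines steer the alcohol to the angeloyl carbonyl, is the established way to acylate hindered secondary alcohols with angelic acid without Z-to-E isomerization; Et3N keeps the medium basic for the ketal, the only free hydroxyl is capped before the ketone is unveiled, and no stereocentre changes.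

Step 8
Reactants: 12 C2-O-angeloyl epoxy ketal
Product: 14 (1R,2S,3S,4R,6R)-3-hydroxy-1-methyl-4-(6-methyl-3-oxohepta-1,5-dien-2-yl)-7-oxabicyclo[4.1.0]heptan-2-yl (2Z)-2-methylbut-2-enoate, via cyclic hemiketal 13 (not isolated)
Conditions: PPTS (0.2 equiv), acetone–H2O 10:1, 0 °C to rt; used at once
Reagents that add atoms: water, O
Why: mild acid hydrolysis of the mixed methyl ketal through the allyl-stabilized cyclic oxocarbenium ion releases the C8 ketone and the C1 hydroxyl together and removes the stereorandom ketal carbon, while the epoxide survives because its cis ester and hydroxyl neighbours cannot attack it from the rear.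

Step 9
Reactants: 14 hydroxy enone
Product: 15 (1R,2S,3S,4R,6R)-3-hydroxy-4-[(3S)-3-hydroxy-6-methylhepta-1,5-dien-2-yl]-1-methyl-7-oxabicyclo[4.1.0]heptan-2-yl (2Z)-2-methylbut-2-enoate
Conditions: (R)-2-methyl-CBS-oxazaborolidine (0.5 equiv), catecholborane (3 equiv), toluene, −78 °C; MeOH, then aq. NaHCO3
Reagents that add atoms: none
Why: Corey–Bakshi–Shibata reduction in which the α-branched alkenyl carbon C7 is the large and the C9 methylene the small ketone substituent, so the (R)-oxazaborolidine gives the (8S)-allylic alcohol under catalyst control (same sense as acetophenone to (S)-1-phenylethanol), catecholborane at −78 °C sparing ester, epoxide and alkenes and the excess covering the free C1 hydroxyl.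

Step 10
Reactants: 15 (8S)-diol; 11 angelic 2,4,6-trichlorobenzoic anhydride
Product: 16 (1R,2S,3S,4R,6R)-1-methyl-4-[(3S)-6-methyl-3-{[(2Z)-2-methylbut-2-enoyl]oxy}hepta-1,5-dien-2-yl]-7-oxabicyclo[4.1.0]heptane-2,3-diyl bis[(2Z)-2-methylbut-2-enoate]
Conditions: 11 (6 equiv), Et3N (6 equiv), toluene, 75 °C (no DMAP)
Reagents that add atoms: none
Why: the same DMAP-free Yamaguchi angeloylation with the stock mixed anhydride now esterifies the C1 and C8 hydroxyls without touching a stereocentre, and any C2-to-C1 acyl migration beforehand is harmless because both positions end as angelates.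

Step 11
Reactants: 16 tris-angelate diene
Product: 17 (1R,2S,3S,4R,6R)-4-[(3S)-4-[(2R)-3,3-dimethyloxiran-2-yl]-3-{[(2Z)-2-methylbut-2-enoyl]oxy}but-1-en-2-yl]-1-methyl-7-oxabicyclo[4.1.0]heptane-2,3-diyl bis[(2Z)-2-methylbut-2-enoate] (target)
Conditions: D-fructose-derived Shi ketone (0.3 equiv), Oxone (2KHSO5·KHSO4·K2SO4), K2CO3, Bu4NHSO4 (cat.), MeCN–CH2(OMe)2, aq. Na2B4O7 buffer (pH 10.5), 0 °C
Reagents that add atoms: potassium peroxymonosulfate (KHSO5 of Oxone), [K+].[O-]S(=O)(=O)OO
Why: Shi asymmetric epoxidation, in which the chiral dioxirane attacks only the electron-rich trisubstituted prenyl alkene (the angelate alkenes are electron-poor and the 1,1-disubstituted alkene is flanked by an allylic ester) through the spiro transition state that gives (R)-epoxides from R–CH=CMe2 olefins, sets C10 = R under catalyst control.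

## Compound list

1 | toluene | Cc1ccccc1 | starting material
2 | (1S,2R)-3-methylcyclohexa-3,5-diene-1,2-diol | CC1=CC=C[C@H](O)[C@@H]1O | intermediate
3 | methoxyallene (1-methoxypropa-1,2-diene) | C=C=COC | starting material
4 | prenyl bromide (1-bromo-3-methylbut-2-ene) | CC(C)=CCBr | starting material
5 | 1-lithio-1-methoxyallene | C=C=C([Li])OC | intermediate (not isolated)
6 | 3-methoxy-6-methylhepta-1,2,5-triene | C=C=C(OC)CC=C(C)C | intermediate
7 | (1R,6S)-6-[(2-bromo-3-methoxy-6-methylhepta-1,5-dien-3-yl)oxy]-2-methylcyclohexa-2,4-dien-1-ol (ketal epimers) | CC1=CC=C[C@H](OC(OC)(CC=C(C)C)C(Br)=C)[C@@H]1O | intermediate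
8 | (3aR,7R,7aS)-2-methoxy-6-methyl-3-methylidene-2-(3-methylbut-2-en-1-yl)-2,3,3a,4,7,7a-hexahydro-1-benzofuran-7-ol (ketal epimers) | C=C1[C@H]2CC=C(C)[C@@H](O)[C@H]2OC1(OC)CC=C(C)C | intermediate
9 | epoxy alcohol: 8 with the ring alkene as an oxirane cis to the C2 hydroxyl (ketal epimers) | C=C1[C@H]2C[C@H]3O[C@@]3(C)[C@@H](O)[C@H]2OC1(OC)CC=C(C)C | intermediate
10 | angelic acid ((2Z)-2-methylbut-2-enoic acid) | C/C=C(/C)C(=O)O | starting material
11 | angelic 2,4,6-trichlorobenzoic anhydride | C/C=C(/C)C(=O)OC(=O)c1c(Cl)cc(Cl)cc1Cl | intermediate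
12 | C2-O-angeloyl epoxy ketal: 9 with its C2 hydroxyl as the (2Z)-2-methylbut-2-enoate (ketal epimers) | C=C1[C@H]2C[C@H]3O[C@@]3(C)[C@@H](OC(=O)/C(C)=C\C)[C@H]2OC1(OC)CC=C(C)C | intermediate
13 | cyclic hemiketal (12 with OH in place of OMe) | C=C1[C@H]2C[C@H]3O[C@@]3(C)[C@@H](OC(=O)/C(C)=C\C)[C@H]2OC1(O)CC=C(C)C | intermediate (not isolated)
14 | (1R,2S,3S,4R,6R)-3-hydroxy-1-methyl-4-(6-methyl-3-oxohepta-1,5-dien-2-yl)-7-oxabicyclo[4.1.0]heptan-2-yl (2Z)-2-methylbut-2-enoate | C=C(C(=O)CC=C(C)C)[C@H]1C[C@H]2O[C@@]2(C)[C@@H](OC(=O)/C(C)=C\C)[C@H]1O | intermediate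
15 | (1R,2S,3S,4R,6R)-3-hydroxy-4-[(3S)-3-hydroxy-6-methylhepta-1,5-dien-2-yl]-1-methyl-7-oxabicyclo[4.1.0]heptan-2-yl (2Z)-2-methylbut-2-enoate | C=C([C@H](CC=C(C)C)O)[C@H]1C[C@H]2O[C@@]2(C)[C@@H](OC(=O)/C(C)=C\C)[C@H]1O | intermediate
16 | (1R,2S,3S,4R,6R)-1-methyl-4-[(3S)-6-methyl-3-{[(2Z)-2-methylbut-2-enoyl]oxy}hepta-1,5-dien-2-yl]-7-oxabicyclo[4.1.0]heptane-2,3-diyl bis[(2Z)-2-methylbut-2-enoate] | C=C([C@H](CC=C(C)C)OC(=O)/C(C)=C\C)[C@H]1C[C@H]2O[C@@]2(C)[C@@H](OC(=O)/C(C)=C\C)[C@H]1OC(=O)/C(C)=C\C | intermediate
17 | (1R,2S,3S,4R,6R)-4-[(3S)-4-[(2R)-3,3-dimethyloxiran-2-yl]-3-{[(2Z)-2-methylbut-2-enoyl]oxy}but-1-en-2-yl]-1-methyl-7-oxabicyclo[4.1.0]heptane-2,3-diyl bis[(2Z)-2-methylbut-2-enoate] | C=C([C@H](C[C@H]1OC1(C)C)OC(=O)/C(C)=C\C)[C@H]1C[C@H]2O[C@@]2(C)[C@@H](OC(=O)/C(C)=C\C)[C@H]1OC(=O)/C(C)=C\C | target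

## Totals

Total step count: 11. Longest linear sequence: 9 steps (toluene through steps 1, 3, 4, 5, 7, 8, 9, 10 and 11; the allene branch, step 2, joins at step 3 and the anhydride branch, step 6, joins at steps 7 and 10).

## Three steps most likely to fail

**Step 3 (regioselective bromoketalization of the free diol).** The risk is C1/C2 mixtures, bis-ketal formation or bromination of the diene. The fallback replaces steric discrimination in one step by a protecting-group-controlled sequence; it sets out from 2 and comes back to the route at 8. TBSCl/imidazole in DMF at −40 °C silylates the less hindered hydroxyl to give the C1-O-TBS ether of 2 F1. 4-Methoxybenzyl bromide/Ag2O in CH2Cl2 then caps the remaining hydroxyl without base-induced silyl migration, giving the C1-O-TBS C2-O-PMB diether of 2 F2. Bu4NF buffered with AcOH frees C1–OH, giving the C2-O-PMB ether of 2 F3. Bromoketalization with 6 and NBS, now with a single hydroxyl, gives the C2-O-PMB analogue of 7 F4. Bu3SnH/AIBN cyclization as in step 4 gives the C2-O-PMB ether of 8 F5, and DDQ in CH2Cl2/pH 7 buffer removes the PMB group and returns 8.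

**Step 4 (radical cyclization and allyl-radical quench).** The risk is hydrogen delivery at C3 instead of C5, and loss of the diene at 80 °C. The fallback abandons the radical chain for a two-electron organopalladium cyclization; it sets out from 7 and comes back at 8 without any new compound. With Pd(PPh3)4 (5 mol %) and Bu3SnH added by syringe pump in THF at 60 °C, oxidative addition of the vinyl C–Br bond to zerovalent palladium is followed by syn 5-exo carbopalladation of C6, again necessarily on the face of the tether oxygen. Tin hydride then transfers hydride to the π-allylpalladium, and reductive elimination occurs at the less substituted C5 terminus, the regiochemistry known for palladium/tin hydride reductions of allylic electrophiles.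

**Step 9 (CBS reduction of the hydroxy enone).** The risk is that 14 rests largely as hemiketal 13 and reduces slowly, that the free hydroxyl erodes catalyst control, or that the skipped enone isomerizes. The fallback gives up reagent control for reduce–separate–recycle; it sets out from 14 and comes back at 15. Luche reduction (NaBH4, CeCl3·7H2O, MeOH, −78 °C) is fast and strictly 1,2, and gives 15 together with the C8 epimer of 15 F6. The epimers are separated by chromatography, and the unwanted one is returned to 14 with MnO2 in CH2Cl2, which oxidizes only the allylic C8 hydroxyl, and is resubmitted.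

## Further compounds

F1 | step 3 | C1-O-TBS ether of 2, (1R,6S)-6-[(tert-butyldimethylsilyl)oxy]-2-methylcyclohexa-2,4-dien-1-ol | CC1=CC=C[C@H](O[Si](C)(C)C(C)(C)C)[C@@H]1O
F2 | step 3 | C1-O-TBS C2-O-PMB diether of 2 | CC1=CC=C[C@H](O[Si](C)(C)C(C)(C)C)[C@@H]1OCc2ccc(OC)cc2
F3 | step 3 | C2-O-PMB ether of 2, (1S,6R)-6-[(4-methoxybenzyl)oxy]-5-methylcyclohexa-2,4-dien-1-ol | CC1=CC=C[C@H](O)[C@@H]1OCc2ccc(OC)cc2
F4 | step 3 | C2-O-PMB analogue of 7 (ketal epimers) | CC1=CC=C[C@H](OC(OC)(CC=C(C)C)C(Br)=C)[C@@H]1OCc2ccc(OC)cc2
F5 | step 3 | C2-O-PMB ether of 8 (ketal epimers) | C=C1[C@H]2CC=C(C)[C@@H](OCc3ccc(OC)cc3)[C@H]2OC1(OC)CC=C(C)C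
F0 | step 4 | none | none
F6 | step 9 | C8 epimer of 15 ((8R)-allylic alcohol) | C=C([C@@H](CC=C(C)C)O)[C@H]1C[C@H]2O[C@@]2(C)[C@@H](OC(=O)/C(C)=C\C)[C@H]1O
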